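**Retrosynthetic overview**
- The target is opened at the O1–C2 bond (the last step and the stereo-defining one). This gives a racemic 1-aryl-3-(2-hydroxyaryl)propan-1-ol, to be closed enantioconvergently by a chiral confined Brønsted acid.
- The racemic alcohol comes from a 2-hydroxychalcone by saturation of C=C and reduction of C=O.
- The chalcone comes from a Claisen–Schmidt condensation of 3',4',5'-trimethoxyacetophenone (ring B) with 2-hydroxy-3,4-dimethoxybenzaldehyde (ring A).
- Rings A and B are bought; the pyran ring C is the only ring made, in step 3.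

Assumption: both aromatic starting materials are catalogue compounds, and acid A is bought or prepared separately and not counted as a step.
Assumption: acid A is used as the enantiomer that gives (2S); the sense is checked by chiral HPLC on the first run.
Acid A = imidodiphosphorimidate HN[P(=NSO2CF3)(O2L)]2, where each O2L is the same enantiomer of 3,3'-bis[3,5-bis(trifluoromethyl)phenyl]-1,1'-binaphthalene-2,2'-diolate bound to phosphorus through both oxygens.

**Step 1**
Reactants: 1 2-hydroxy-3,4-dimethoxybenzaldehyde; 2 1-(3,4,5-trimethoxyphenyl)ethanone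
Product: 4 (E)-3-(2-hydroxy-3,4-dimethoxyphenyl)-1-(3,4,5-trimethoxyphenyl)prop-2-en-1-one, via aldol adduct 3 (not isolated)
Conditions: KOH (3 equiv), EtOH–H2O, 25 °C, 24 h; then AcOH to pH 6
Reagents that add atoms: none
Why: Claisen–Schmidt condensation, in which the methyl ketone enolate adds to the non-enolisable aldehyde and the β-hydroxy ketone 3 loses water by E1cB to the conjugated (E)-enone; excess KOH is used because the phenol is deprotonated first, and no stereocentre is carried forward.

**Step 2**
Reactants: 4 (E)-3-(2-hydroxy-3,4-dimethoxyphenyl)-1-(3,4,5-trimethoxyphenyl)prop-2-en-1-one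
Product: 6 rac-3-(2-hydroxy-3,4-dimethoxyphenyl)-1-(3,4,5-trimethoxyphenyl)propan-1-ol, via saturated ketone 5 (not isolated)
Conditions: H2 (1 atm), 5% Pd/C, EtOAc, 25 °C; filter; then NaBH4, MeOH–THF, 0 °C
Reagents that add atoms: none
Why: Heterogeneous catalytic hydrogenation saturates the conjugated C=C under neutral conditions and sodium borohydride reduction then converts the aryl ketone 5 to the carbinol, which is deliberately racemic because step 3 is enantioconvergent.

**Step 3**
Reactants: 6 rac-3-(2-hydroxy-3,4-dimethoxyphenyl)-1-(3,4,5-trimethoxyphenyl)propan-1-ol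
Product: 8 (2S)-7,8,3',4',5'-pentamethoxyflavan, via benzylic cation 7 (not isolated)
Conditions: acid A, HN[P(=NSO2CF3)(O2L)]2 (5 mol %, enantiomer giving 2S), 5 Å molecular sieves, toluene (0.02 M), 0 to 25 °C
Reagents that add atoms: none
Why: Proposed new method: catalytic enantioconvergent dehydrative SN1 cycloetherification, in which the strongly acidic confined acid protonates the benzylic hydroxyl of either enantiomer of 6 and releases water to give the planar, para-methoxy-stabilised cation 7 as a contact ion pair with the chiral anion (the carbinol configuration is erased), the phenol OH hydrogen-bonds to a sulfonylimide site of the anion and closes the six-membered ring on one enantiotopic face through a chair-like transition state with the aryl group equatorial, so C2 is set as S under catalyst control; the closest known reaction types are the chiral N-triflylphosphoramide-controlled ring closure of phenol-tethered allylic cations to 2H-chromenes and confined-acid intramolecular hydroalkoxylation of alkenes, neither shown for a saturated secondary benzylic alcohol giving a flavan.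

**Compound list**
1 | 2-hydroxy-3,4-dimethoxybenzaldehyde | O=Cc1ccc(OC)c(OC)c1O | starting material
2 | 1-(3,4,5-trimethoxyphenyl)ethanone (3',4',5'-trimethoxyacetophenone) | CC(=O)c1cc(OC)c(OC)c(OC)c1 | starting material
3 | rac-3-hydroxy-3-(2-hydroxy-3,4-dimethoxyphenyl)-1-(3,4,5-trimethoxyphenyl)propan-1-one (aldol adduct, not isolated) | COc1cc(cc(OC)c1OC)C(=O)CC(O)c1ccc(OC)c(OC)c1O | intermediate
4 | (E)-3-(2-hydroxy-3,4-dimethoxyphenyl)-1-(3,4,5-trimethoxyphenyl)prop-2-en-1-one | COc1cc(cc(OC)c1OC)C(=O)/C=C/c1ccc(OC)c(OC)c1O | intermediate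
5 | 3-(2-hydroxy-3,4-dimethoxyphenyl)-1-(3,4,5-trimethoxyphenyl)propan-1-one (saturated ketone, not isolated) | COc1cc(cc(OC)c1OC)C(=O)CCc1ccc(OC)c(OC)c1O | intermediate
6 | rac-3-(2-hydroxy-3,4-dimethoxyphenyl)-1-(3,4,5-trimethoxyphenyl)propan-1-ol | COc1cc(cc(OC)c1OC)C(O)CCc1ccc(OC)c(OC)c1O | intermediate
7 | 3-(2-hydroxy-3,4-dimethoxyphenyl)-1-(3,4,5-trimethoxyphenyl)propan-1-ylium, ion-paired with the conjugate base of acid A (not isolated) | COc1cc(cc(OC)c1OC)[CH+]CCc1ccc(OC)c(OC)c1O | intermediate
8 | (2S)-7,8-dimethoxy-2-(3,4,5-trimethoxyphenyl)chromane, i.e. (2S)-7,8,3',4',5'-pentamethoxyflavan | COc1cc([C@@H]2CCc3ccc(OC)c(OC)c3O2)cc(OC)c1OC | target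

**Summary**
Total step count: 3. Longest linear sequence: 3 steps (1 or 2 → 4 → 6 → 8).

**Steps most likely to fail, with fallbacks**

Step 3 (the proposed new step) is the most likely to fail.
- The cation is only moderately stabilised, because the 4-methoxy group is twisted by its two neighbours, so ionisation may be slow.
- The product can reopen at C2–O under the acid and lose ee if left after full conversion.
- The cation can instead close onto ring A, para to the 8-methoxy group, to give a 1-arylindane.

The fallback uses known chemistry and sets out from 5, which is isolated by stopping step 2 after the hydrogenation stage. Asymmetric transfer hydrogenation with RuCl[(R,R)-TsDPEN](p-cymene) in HCO2H/Et3N (5:2) at 25 °C gives (R)-3-(2-hydroxy-3,4-dimethoxyphenyl)-1-(3,4,5-trimethoxyphenyl)propan-1-ol F1. An intramolecular Mitsunobu reaction (PPh3, diisopropyl azodicarboxylate, THF, 0 °C) then closes O1–C2 with inversion. This comes back to the route at 8.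

Step 1 is second. The aldehyde is deactivated twice over, as a phenoxide and by the para-methoxy group, so the condensation may stall at low conversion.

The fallback sets out from 1. Benzylation (BnBr, K2CO3, DMF, 25 °C) gives 2-(benzyloxy)-3,4-dimethoxybenzaldehyde F2. Claisen–Schmidt condensation of this with 2 (KOH, EtOH, 25 °C) passes through rac-3-[2-(benzyloxy)-3,4-dimethoxyphenyl]-3-hydroxy-1-(3,4,5-trimethoxyphenyl)propan-1-one F3 (not isolated) to (E)-3-[2-(benzyloxy)-3,4-dimethoxyphenyl]-1-(3,4,5-trimethoxyphenyl)prop-2-en-1-one F4. Hydrogenation (H2, 5% Pd/C, EtOAc–EtOH) saturates the alkene and cleaves the benzyl ether in the same operation. This comes back to the route at 5, which goes on through the NaBH4 stage of step 2.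

Step 2 is third. Over Pd/C the electron-rich benzylic C–O bond may be hydrogenolysed to the 1,3-diarylpropane once some ketone has been reduced.

The fallback sets out from 4 and reverses the order of the two reductions without a heterogeneous metal. Luche 1,2-reduction (NaBH4, CeCl3·7H2O, MeOH, −20 °C) gives rac-(E)-3-(2-hydroxy-3,4-dimethoxyphenyl)-1-(3,4,5-trimethoxyphenyl)prop-2-en-1-ol F5. F5 is kept buffered because acid closes it to a racemic flav-3-ene. Diimide saturation of the alkene (2-nitrobenzenesulfonohydrazide, Et3N, CH2Cl2, 25 °C) then comes back to the route at 6.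

**Further compounds**
F1 | step 3 | (R)-3-(2-hydroxy-3,4-dimethoxyphenyl)-1-(3,4,5-trimethoxyphenyl)propan-1-ol | COc1cc(cc(OC)c1OC)[C@H](O)CCc1ccc(OC)c(OC)c1O
F2 | step 1 | 2-(benzyloxy)-3,4-dimethoxybenzaldehyde | O=Cc1ccc(OC)c(OC)c1OCc1ccccc1
F3 | step 1 | rac-3-[2-(benzyloxy)-3,4-dimethoxyphenyl]-3-hydroxy-1-(3,4,5-trimethoxyphenyl)propan-1-one | COc1cc(cc(OC)c1OC)C(=O)CC(O)c1ccc(OC)c(OC)c1OCc1ccccc1
F4 | step 1 | (E)-3-[2-(benzyloxy)-3,4-dimethoxyphenyl]-1-(3,4,5-trimethoxyphenyl)prop-2-en-1-one | COc1cc(cc(OC)c1OC)C(=O)/C=C/c1ccc(OC)c(OC)c1OCc1ccccc1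
F5 | step 2 | rac-(E)-3-(2-hydroxy-3,4-dimethoxyphenyl)-1-(3,4,5-trimethoxyphenyl)prop-2-en-1-ol | COc1cc(cc(OC)c1OC)C(O)/C=C/c1ccc(OC)c(OC)c1O
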